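**Strategy.** Everything rests on closing the cyclohexa-2,5-dienone ring last, at its trisubstituted alkene C5=C6 (ring numbered from the quaternary C1–OMe; enol ether C2=C3, ketone C4, allyl on C5). This enone alkene is an aldol-condensation retron. The acyclic precursor is an (E)-β-methoxy enone with a pent-4-enoyl ketone and a formyl group on the quaternary carbon. Its only enolisable CH2 attacks the non-enolisable aldehyde, and dehydration delivers the dienone with the vinylogous ester regiochemistry already fixed. The side-chain stereocentres come from an Evans syn aldol, the quaternary centre from a chelation-controlled ethynyl Grignard addition.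

Key step: step 10

Remark: in CH2Cl2 without a participating solvent, the ozonolysis intermediate is taken to be the secondary ozonide.

**Step 1**
Reactants: 1 (R)-4-benzyl-3-propionyloxazolidin-2-one; 2 3,4-dimethoxybenzaldehyde
Product: 5 (R)-4-benzyl-3-[(2R,3R)-3-(3,4-dimethoxyphenyl)-3-hydroxy-2-methylpropanoyl]oxazolidin-2-one, via dibutylboron (Z)-enolate 3 (not isolated), via dibutylboron aldolate 4 (not isolated)
Conditions: Bu2BOTf, i-Pr2NEt, CH2Cl2, 0 °C; then 2, −78 → 0 °C; then pH 7 buffer, MeOH, 30% H2O2, 0 °C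
Reagents that add atoms: none
Why: Evans syn aldol: the (Z)-boron enolate reacts through a Zimmerman–Traxler chair on the enolate face opposite the benzyl group of the (R)-auxiliary, which should set both side-chain stereocentres as (2R,3R), syn.

**Step 2**
Reactants: 5 (R)-4-benzyl-3-[(2R,3R)-3-(3,4-dimethoxyphenyl)-3-hydroxy-2-methylpropanoyl]oxazolidin-2-one
Product: 6 (2R,3R)-3-(3,4-dimethoxyphenyl)-3-hydroxy-N-methoxy-N,2-dimethylpropanamide
Conditions: MeNH(OMe)·HCl, AlMe3, CH2Cl2, −20 → 0 °C; aqueous potassium sodium tartrate work-up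
Reagents that add atoms: N,O-dimethylhydroxylamine hydrochloride, CNOC.Cl
Why: Weinreb aminolysis of the imide by the aluminium amide formed in the flask occurs at the exocyclic carbonyl, assisted by the free β-hydroxyl, without epimerisation of the α-centre.

**Step 3**
Reactants: 6 (2R,3R)-3-(3,4-dimethoxyphenyl)-3-hydroxy-N-methoxy-N,2-dimethylpropanamide; 7 vinylmagnesium bromide (CH2=CHMgBr)
Product: 8 (4R,5R)-5-(3,4-dimethoxyphenyl)-5-hydroxy-4-methylpent-1-en-3-one
Conditions: 7 (3.5 equiv), THF, −78 → 0 °C; inverse quench into cold 1 M HCl; used crude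
Reagents that add atoms: none
Why: Weinreb ketone synthesis: after deprotonation of the hydroxyl, the chelated tetrahedral magnesium intermediate stops at the mono-adduct and collapses to the vinyl ketone only on the cold acidic quench, which also keeps the liberated amine from adding to the enone.

**Step 4**
Reactants: 8 (4R,5R)-5-(3,4-dimethoxyphenyl)-5-hydroxy-4-methylpent-1-en-3-one; 9 ethynylmagnesium bromide (HC≡CMgBr)
Product: 10 (3R,4R,5R)-5-(3,4-dimethoxyphenyl)-3-ethynyl-4-methylpent-1-ene-3,5-diol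
Conditions: 9 (4 equiv), THF/CH2Cl2, −78 → −30 °C; aqueous NH4Cl
Reagents that add atoms: none
Why: Chelation-controlled Grignard 1,2-addition: the first equivalent forms the magnesium alkoxide, which chelates the ketone oxygen in a six-membered chair with aryl equatorial and the C4 methyl axial, so the acetylide should add to the carbonyl face anti to that methyl group and give the (3R) tertiary carbinol.

**Step 5**
Reactants: 10 (3R,4R,5R)-5-(3,4-dimethoxyphenyl)-3-ethynyl-4-methylpent-1-ene-3,5-diol
Product: 11 (1R,2R,3R)-1-(3,4-dimethoxyphenyl)-3-ethynyl-3-hydroxy-2-methylpent-4-en-1-yl acetate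
Conditions: Ac2O (1.2 equiv), pyridine, DMAP (cat.), CH2Cl2, 0 °C
Reagents that add atoms: acetic anhydride, CC(=O)OC(C)=O
Why: DMAP-catalysed acylation discriminates the secondary benzylic hydroxyl from the hindered tertiary propargylic one, so only the former should be acetylated.

**Step 6**
Reactants: 11 (1R,2R,3R)-1-(3,4-dimethoxyphenyl)-3-ethynyl-3-hydroxy-2-methylpent-4-en-1-yl acetate
Product: 12 (1R,2R,3R)-1-(3,4-dimethoxyphenyl)-3-ethynyl-3-methoxy-2-methylpent-4-en-1-yl acetate
Conditions: MeOTf, 2,6-di-tert-butyl-4-methylpyridine, CH2Cl2, 0 °C → rt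
Reagents that add atoms: methyl trifluoromethanesulfonate, COS(=O)(=O)C(F)(F)F
Why: O-Methylation with methyl triflate and a hindered non-nucleophilic pyridine proceeds without forming an alkoxide, so the tertiary hydroxyl should be etherified while the acetate neither migrates nor cleaves.

**Step 7**
Reactants: 12 (1R,2R,3R)-1-(3,4-dimethoxyphenyl)-3-ethynyl-3-methoxy-2-methylpent-4-en-1-yl acetate
Product: 14 (1R,2R,3R)-1-(3,4-dimethoxyphenyl)-3-formyl-3-methoxy-2-methylpent-4-yn-1-yl acetate, via secondary ozonide 13 (not isolated)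
Conditions: O3, CH2Cl2, −78 °C (Sudan Red 7B end point); then Me2S, −78 °C → rt
Reagents that add atoms: ozone, [O-][O+]=O
Why: Ozonolysis with reductive work-up: ozone adds to the vinyl group much faster than to the terminal alkyne or the dimethoxyarene, and the indicator dye marks the end point, unmasking the formyl group on the quaternary carbon.

**Step 8**
Reactants: 14 (1R,2R,3R)-1-(3,4-dimethoxyphenyl)-3-formyl-3-methoxy-2-methylpent-4-yn-1-yl acetate; 15 pent-4-enoyl chloride
Product: 16 (1R,2R,3R)-1-(3,4-dimethoxyphenyl)-3-formyl-3-methoxy-2-methyl-6-oxodec-9-en-4-yn-1-yl acetate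
Conditions: PdCl2(PPh3)2 (2 mol%), CuI (4 mol%), Et3N (1.2 equiv), THF, rt
Reagents that add atoms: none
Why: Acyl Sonogashira coupling: the copper acetylide transmetalates to the acylpalladium chloride and reductive elimination gives the ynone under conditions that leave the aldehyde and acetate alone.

**Step 9**
Reactants: 16 (1R,2R,3R)-1-(3,4-dimethoxyphenyl)-3-formyl-3-methoxy-2-methyl-6-oxodec-9-en-4-yn-1-yl acetate
Product: 17 (1R,2R,3R,4E)-1-(3,4-dimethoxyphenyl)-3-formyl-3,4-dimethoxy-2-methyl-6-oxodeca-4,9-dien-1-yl acetate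
Conditions: MeOH (5 equiv), PMe3 (10 mol%), CH2Cl2, 0 °C → rt
Reagents that add atoms: methanol, CO
Why: Phosphine-catalysed oxa-Michael addition of methanol to the ynone places OMe on the β-carbon, and the (E) isomer (OMe trans to the carbonyl, acyl cis to the quaternary carbon) is expected because protonation occurs anti to the bulky quaternary carbon and β-alkoxy enones prefer this arrangement.

**Step 10**
Reactants: 17 (1R,2R,3R,4E)-1-(3,4-dimethoxyphenyl)-3-formyl-3,4-dimethoxy-2-methyl-6-oxodeca-4,9-dien-1-yl acetate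
Product: 20 (1R,2R)-1-(3,4-dimethoxyphenyl)-2-[(1R)-1,2-dimethoxy-4-oxo-5-(prop-2-en-1-yl)cyclohexa-2,5-dien-1-yl]propyl acetate, via lithium aldolate 18 (not isolated), via aldol mesylate 19 (not isolated)
Conditions: LiN(SiMe3)2 (1.1 equiv), THF, −78 °C; then MsCl, −78 → 0 °C; then DBU, 0 °C → rt
Reagents that add atoms: none
Why: LiN(SiMe3)2 deprotonates the ketone CH2 of the pent-4-enoyl group, the only enolisable position of 17 (the formyl group has no α-hydrogen, the γ-carbon of the vinylogous ester is quaternary), and the cross-conjugated enolate adds to the formyl carbon to give aldolate 18, whose mesylate 19 loses methanesulfonate by E1cB elimination with DBU to leave the ring C5=C6 bond. The closest known reaction type is the intramolecular aldol condensation of a kinetic α'-enolate of a β-alkoxy enone with an aldehyde. The cyclohexadienone ring closes in a 6-(enolexo)-exo-trig mode. No stereocentre of the target is made: the two new sp3 ring carbons of 18 and 19 become sp2 on elimination, while the quaternary carbon, which has no hydrogen, and the two side-chain centres are untouched at −78 °C. The step needs deprotonation to beat addition of the amide to the aldehyde, secured by the neopentyl-type hindered formyl group and the low temperature, and it needs the quaternary carbon and the acyl group cis on the enol ether alkene, secured by the (E) geometry of 17. Elimination can only run towards the allyl-bearing carbon because the other neighbour of the carbinol carbon is quaternary, and before step 9 the linear ynone 16 cannot cyclise at all.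

**Compound list**
1 | (R)-4-benzyl-3-propionyloxazolidin-2-one | CCC(=O)N1[C@H](Cc2ccccc2)COC1=O | starting material
2 | 3,4-dimethoxybenzaldehyde | COc1ccc(C=O)cc1OC | starting material
3 | (R)-4-benzyl-3-[(Z)-1-(dibutylboranyloxy)prop-1-en-1-yl]oxazolidin-2-one | CCCCB(CCCC)O/C(=C\C)N1[C@H](Cc2ccccc2)COC1=O | intermediate (not isolated)
4 | (R)-4-benzyl-3-[(2R,3R)-3-(dibutylboranyloxy)-3-(3,4-dimethoxyphenyl)-2-methylpropanoyl]oxazolidin-2-one | O=C1OC[C@@H](Cc2ccccc2)N1C(=O)[C@H](C)[C@@H](OB(CCCC)CCCC)c1ccc(OC)c(OC)c1 | intermediate (not isolated)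
5 | (R)-4-benzyl-3-[(2R,3R)-3-(3,4-dimethoxyphenyl)-3-hydroxy-2-methylpropanoyl]oxazolidin-2-one | O=C1OC[C@@H](Cc2ccccc2)N1C(=O)[C@H](C)[C@@H](O)c1ccc(OC)c(OC)c1 | intermediate
6 | (2R,3R)-3-(3,4-dimethoxyphenyl)-3-hydroxy-N-methoxy-N,2-dimethylpropanamide | CON(C)C(=O)[C@H](C)[C@@H](O)c1ccc(OC)c(OC)c1 | intermediate
7 | vinylmagnesium bromide | C=C[Mg]Br | starting material
8 | (4R,5R)-5-(3,4-dimethoxyphenyl)-5-hydroxy-4-methylpent-1-en-3-one | C=CC(=O)[C@H](C)[C@@H](O)c1ccc(OC)c(OC)c1 | intermediate
9 | ethynylmagnesium bromide | C#C[Mg]Br | starting material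
10 | (3R,4R,5R)-5-(3,4-dimethoxyphenyl)-3-ethynyl-4-methylpent-1-ene-3,5-diol | C=C[C@@](O)([C@H](C)[C@@H](O)c1ccc(OC)c(OC)c1)C#C | intermediate
11 | (1R,2R,3R)-1-(3,4-dimethoxyphenyl)-3-ethynyl-3-hydroxy-2-methylpent-4-en-1-yl acetate | C=C[C@@](O)([C@H](C)[C@@H](OC(C)=O)c1ccc(OC)c(OC)c1)C#C | intermediate
12 | (1R,2R,3R)-1-(3,4-dimethoxyphenyl)-3-ethynyl-3-methoxy-2-methylpent-4-en-1-yl acetate | C=C[C@@](OC)([C@H](C)[C@@H](OC(C)=O)c1ccc(OC)c(OC)c1)C#C | intermediate
13 | (1R,2R,3R)-1-(3,4-dimethoxyphenyl)-3-ethynyl-3-methoxy-2-methyl-3-(1,2,4-trioxolan-3-yl)propyl acetate (ozonide carbon unassigned) | C1OC(OO1)[C@@](OC)([C@H](C)[C@@H](OC(C)=O)c1ccc(OC)c(OC)c1)C#C | intermediate (not isolated)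
14 | (1R,2R,3R)-1-(3,4-dimethoxyphenyl)-3-formyl-3-methoxy-2-methylpent-4-yn-1-yl acetate | O=C[C@@](OC)([C@H](C)[C@@H](OC(C)=O)c1ccc(OC)c(OC)c1)C#C | intermediate
15 | pent-4-enoyl chloride | C=CCCC(=O)Cl | starting material
16 | (1R,2R,3R)-1-(3,4-dimethoxyphenyl)-3-formyl-3-methoxy-2-methyl-6-oxodec-9-en-4-yn-1-yl acetate | O=C[C@@](OC)([C@H](C)[C@@H](OC(C)=O)c1ccc(OC)c(OC)c1)C#CC(=O)CCC=C | intermediate
17 | (1R,2R,3R,4E)-1-(3,4-dimethoxyphenyl)-3-formyl-3,4-dimethoxy-2-methyl-6-oxodeca-4,9-dien-1-yl acetate | O=C[C@@](OC)([C@H](C)[C@@H](OC(C)=O)c1ccc(OC)c(OC)c1)/C(OC)=C\C(=O)CCC=C | intermediate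
18 | lithium 2-[(1R,2R)-1-acetoxy-1-(3,4-dimethoxyphenyl)propan-2-yl]-2,3-dimethoxy-5-oxo-6-(prop-2-en-1-yl)cyclohex-3-en-1-olate (quaternary carbon and side chain as in 17; the two new ring carbons unassigned) | C=CCC1C([O-])[C@@](OC)([C@H](C)[C@@H](OC(C)=O)c2ccc(OC)c(OC)c2)C(OC)=CC1=O.[Li+] | intermediate (not isolated)
19 | 2-[(1R,2R)-1-acetoxy-1-(3,4-dimethoxyphenyl)propan-2-yl]-2,3-dimethoxy-5-oxo-6-(prop-2-en-1-yl)cyclohex-3-en-1-yl methanesulfonate (same stereochemical remarks as 18) | C=CCC1C(OS(C)(=O)=O)[C@@](OC)([C@H](C)[C@@H](OC(C)=O)c2ccc(OC)c(OC)c2)C(OC)=CC1=O | intermediate (not isolated)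
20 | (1R,2R)-1-(3,4-dimethoxyphenyl)-2-[(1R)-1,2-dimethoxy-4-oxo-5-(prop-2-en-1-yl)cyclohexa-2,5-dien-1-yl]propyl acetate | C=CCC1=C[C@@](OC)([C@H](C)[C@@H](OC(C)=O)c2ccc(OC)c(OC)c2)C(OC)=CC1=O | target

**Total step count:** 10. **Longest linear sequence:** 10 steps.

**Steps most likely to fail**

1. Step 10 (key step). The silylamide may add to the formyl group instead of deprotonating the ketone. The aldolate oxygen may take over the acetyl group. A (Z) fraction of 17 cannot bring enolate and aldehyde together. Fallback: the same ring C=C bond is closed by ring-closing metathesis, which needs neither the aldehyde nor a strong base. It sets out from 12, whose vinyl group is kept. Acyl Sonogashira coupling with 15 (PdCl2(PPh3)2, CuI, Et3N, THF) should give the vinyl ynone F1. PMe3-catalysed addition of MeOH should give the (E)-β-methoxy enone F2. α-Methylenation of the ketone CH2 (paraformaldehyde, i-Pr2NH2+ CF3CO2−, THF, reflux) should give the α-methylene ketone F3. Ring-closing metathesis of F3 with the second-generation Hoveyda–Grubbs catalyst RuCl2(H2IMes)(=CH-C6H4-2-O-i-Pr) (toluene, 60 °C, high dilution) joins the vinyl group on the quaternary carbon to the 1,1-disubstituted enone alkene with loss of ethene. Six-membered closure is expected to outrun eight-membered closure through the allyl group. The fallback comes back to the route at 20.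

2. Step 4. Incomplete chelation in the coordinating solvent may erode facial selectivity, and the magnesium aldolate of 8 may undergo retro-aldol cleavage or epimerise next to the ketone. Fallback: the two carbon groups are introduced in the reverse order under Felkin–Anh instead of chelate control. It sets out from 6. Silylation (t-BuMe2SiOTf, 2,6-lutidine, CH2Cl2) should give the silyl ether F4. LiC≡CSiMe3 (THF, −78 °C) should give the silyl ynone F5. Addition of 7 (THF, −78 °C) anti to the bulky CH(OSi)Ar group should give the tertiary alcohol F6. Because vinyl now enters last, F6 has the same configuration as the chelate product. Bu4NF (THF) removes both silyl groups, and the fallback comes back to the route at 10.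

3. Step 6. The tertiary allylic-propargylic carbinol may ionise under the strongly electrophilic conditions, or methylation may stall at the hindered hydroxyl. Fallback: an alkoxide is methylated while the secondary oxygen carries a base-stable silyl group instead of the acetate. It sets out from 10. t-BuMe2SiOTf (1 equiv), 2,6-lutidine, CH2Cl2, −78 °C should give the secondary silyl ether F7. NaH, MeI, THF, 0 °C should give the methyl ether F8. Bu4NF (THF) should give the alcohol F9. Ac2O, pyridine, DMAP brings the fallback back to the route at 12.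

**Further compounds**
F1 | step 10 | (1R,2R,3R)-1-(3,4-dimethoxyphenyl)-3-ethenyl-3-methoxy-2-methyl-6-oxodec-9-en-4-yn-1-yl acetate | C=C[C@@](OC)([C@H](C)[C@@H](OC(C)=O)c1ccc(OC)c(OC)c1)C#CC(=O)CCC=C
F2 | step 10 | (1R,2R,3R,4E)-1-(3,4-dimethoxyphenyl)-3-ethenyl-3,4-dimethoxy-2-methyl-6-oxodeca-4,9-dien-1-yl acetate | C=C[C@@](OC)([C@H](C)[C@@H](OC(C)=O)c1ccc(OC)c(OC)c1)/C(OC)=C\C(=O)CCC=C
F3 | step 10 | (1R,2R,3R,4E)-1-(3,4-dimethoxyphenyl)-3-ethenyl-3,4-dimethoxy-2-methyl-7-methylidene-6-oxodeca-4,9-dien-1-yl acetate | C=C[C@@](OC)([C@H](C)[C@@H](OC(C)=O)c1ccc(OC)c(OC)c1)/C(OC)=C\C(=O)C(=C)CC=C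
F4 | step 4 | (2R,3R)-3-[(tert-butyldimethylsilyl)oxy]-3-(3,4-dimethoxyphenyl)-N-methoxy-N,2-dimethylpropanamide | CON(C)C(=O)[C@H](C)[C@@H](O[Si](C)(C)C(C)(C)C)c1ccc(OC)c(OC)c1
F5 | step 4 | (4R,5R)-5-[(tert-butyldimethylsilyl)oxy]-5-(3,4-dimethoxyphenyl)-4-methyl-1-(trimethylsilyl)pent-1-yn-3-one | C[Si](C)(C)C#CC(=O)[C@H](C)[C@@H](O[Si](C)(C)C(C)(C)C)c1ccc(OC)c(OC)c1
F6 | step 4 | (3R,4R,5R)-5-[(tert-butyldimethylsilyl)oxy]-5-(3,4-dimethoxyphenyl)-3-ethenyl-4-methyl-1-(trimethylsilyl)pent-1-yn-3-ol | C=C[C@@](O)([C@H](C)[C@@H](O[Si](C)(C)C(C)(C)C)c1ccc(OC)c(OC)c1)C#C[Si](C)(C)C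
F7 | step 6 | (3R,4R,5R)-5-[(tert-butyldimethylsilyl)oxy]-5-(3,4-dimethoxyphenyl)-3-ethynyl-4-methylpent-1-en-3-ol | C=C[C@@](O)([C@H](C)[C@@H](O[Si](C)(C)C(C)(C)C)c1ccc(OC)c(OC)c1)C#C
F8 | step 6 | tert-butyl{[(1R,2R,3R)-1-(3,4-dimethoxyphenyl)-3-ethynyl-3-methoxy-2-methylpent-4-en-1-yl]oxy}dimethylsilane | C=C[C@@](OC)([C@H](C)[C@@H](O[Si](C)(C)C(C)(C)C)c1ccc(OC)c(OC)c1)C#C
F9 | step 6 | (1R,2R,3R)-1-(3,4-dimethoxyphenyl)-3-ethynyl-3-methoxy-2-methylpent-4-en-1-ol | C=C[C@@](OC)([C@H](C)[C@@H](O)c1ccc(OC)c(OC)c1)C#C
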